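Labels: ring carbons C1–C14 (C1 bears acrylate carbon C15, C2 the lactone oxygen, C3 OH, C4 Me, C8 Me/OH, C9=C10, C12–C13 oxirane); C16 = lactone C=O, C17 = exocyclic CH2.
Cuts: silyl ethers and the C12–C13 oxirane first; then the butyrolactone ring (O–C16–C15–C1–C2) at O–C2 and C15–C16, which takes out one CO2 and leaves an alkenyl bromide at C15 and a C2 mesylate of inverted configuration; then the 14-membered ring at C1–C2 (allylchromium + aldehyde); then the chain at (Z)-C9=C10 (Wittig) into a C2–C9 aldehyde and a C10–C14/C1/C15/C17 phosphonium salt.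
Enabling feature: in the lactone ring, C16 and the ring oxygen together are one CO2, C15 is the sp2 carbon of a 1,1-disubstituted alkene, and C2 is a secondary oxygenated carbon γ to C16; carboxylation at C15 followed by 5-exo-tet displacement at C2 therefore builds the ring and, by inversion, its cis fusion.
Forward: fragment A (from (S)-citronellal) and fragment B (from a butynyl ether) → Wittig chain → 14-membered carbocycle (CrCl2) → lactone ring (CO2) → oxirane ring → desilylation.
Stereochemistry: C4 from (S)-citronellal; C3 from L-proline aminoxylation; C8 from Sharpless epoxidation and hydride opening; C1/C2 from the anti, Felkin-selective allylchromium cyclisation, C2 then inverted in the key step; C12/C13 from Shi epoxidation; 9Z from the Wittig reaction, 12E from carboalumination.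

Key step: step 22

Remark: ethyl bromo(triphenylphosphoranylidene)acetate is taken as a purchasable reagent, and the D-fructose-derived epoxidation ketone is taken to give the (R,R)-epoxide of an (E)-trisubstituted alkene, as its usual spiro model predicts.

Step 1
Reactants: 1 (S)-citronellal
Product: 3 (2R,3S)-3,7-dimethyl-2-(N-phenylaminooxy)oct-6-en-1-ol, via aminooxy aldehyde 2 (not isolated)
Conditions: PhNO, L-proline (20 mol %), CHCl3, 4 °C; then NaBH4, EtOH, 0 °C
Reagents that add atoms: nitrosobenzene O=Nc1ccccc1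
Why: Proline enamine catalysis (α-aminoxylation) should deliver the nitroso oxygen to the enamine face fixed by L-proline, setting C3 as (R) under catalyst control beside the existing C4 methyl centre, and NaBH4 then reduces the labile aldehyde.

Step 2
Reactants: 3 (2R,3S)-3,7-dimethyl-2-(N-phenylaminooxy)oct-6-en-1-ol
Product: 4 (2R,3S)-3,7-dimethyloct-6-ene-1,2-diol
Conditions: Zn, AcOH, EtOH, rt
Reagents that add atoms: none
Why: Dissolving-metal reduction cleaves the weak N–O bond and leaves the C–O bond, the stereocentres and the alkene untouched.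

Step 3
Reactants: 4 (2R,3S)-3,7-dimethyloct-6-ene-1,2-diol
Product: 5 (2R,3S)-3,7-dimethyl-1,2-bis(triethylsilyloxy)oct-6-ene
Conditions: Et3SiCl, imidazole, DMF, 0 °C to rt
Reagents that add atoms: chlorotriethylsilane CC[Si](Cl)(CC)CC
Why: Standard silylation of both hydroxyls; the primary triethylsilyl ether later serves as the masked C2 aldehyde and the secondary one as a non-chelating, non-participating group at C3.

Step 4
Reactants: 5 (2R,3S)-3,7-dimethyl-1,2-bis(triethylsilyloxy)oct-6-ene
Product: 6 (2E,6S,7R)-2,6-dimethyl-7,8-bis(triethylsilyloxy)oct-2-en-1-ol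
Conditions: SeO2 (0.5 equiv), t-BuOOH, CH2Cl2, rt
Reagents that add atoms: selenium dioxide O=[Se]=O (transfers the oxygen; re-oxidised by tert-butyl hydroperoxide CC(C)(C)OO)
Why: SeO2 allylic oxidation (ene reaction then 2,3-sigmatropic shift) is selective for the (E)-methyl group of a trisubstituted alkene, which becomes C9.

Step 5
Reactants: 6 (2E,6S,7R)-2,6-dimethyl-7,8-bis(triethylsilyloxy)oct-2-en-1-ol
Product: 7 [(2R,3R)-2-methyl-3-[(3S,4R)-3-methyl-4,5-bis(triethylsilyloxy)pentyl]oxiran-2-yl]methanol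
Conditions: Ti(Oi-Pr)4, D-(−)-diethyl tartrate, t-BuOOH, 4 Å MS, CH2Cl2, −20 °C
Reagents that add atoms: tert-butyl hydroperoxide CC(C)(C)OO
Why: Sharpless asymmetric epoxidation of the (E)-2-methyl allylic alcohol; the D-(−)-tartrate ligand should direct oxygen to the face that gives the (2R,3R)-epoxide and thereby the C8 configuration.

Step 6
Reactants: 7 [(2R,3R)-2-methyl-3-[(3S,4R)-3-methyl-4,5-bis(triethylsilyloxy)pentyl]oxiran-2-yl]methanol
Product: 8 (2S,6S,7R)-2,6-dimethyl-7,8-bis(triethylsilyloxy)octane-1,2-diol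
Conditions: LiAlH4, THF, 0 °C
Reagents that add atoms: none
Why: Hydride opens the trisubstituted epoxide by SN2 attack at the less substituted carbon (C7), so the C8–O bond and its configuration survive as the tertiary alcohol.

Step 7
Reactants: 8 (2S,6S,7R)-2,6-dimethyl-7,8-bis(triethylsilyloxy)octane-1,2-diol
Product: 9 (2S,6S,7R)-2-hydroxy-2,6-dimethyl-7,8-bis(triethylsilyloxy)octanal
Conditions: SO3·pyridine, DMSO, i-Pr2NEt, CH2Cl2, 0 °C
Reagents that add atoms: none
Why: Parikh–Doering oxidation converts only the primary hydroxyl; the tertiary one cannot be oxidised, C8 has no α-hydrogen, and the silyl ethers are stable to these non-acidic conditions.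

Step 8
Reactants: 9 (2S,6S,7R)-2-hydroxy-2,6-dimethyl-7,8-bis(triethylsilyloxy)octanal
Product: 10 (2S,6S,7R)-2,6-dimethyl-2,7,8-tris(triethylsilyloxy)octanal (fragment A)
Conditions: Et3SiOTf, 2,6-lutidine, CH2Cl2, −78 °C
Reagents that add atoms: triethylsilyl triflate CC[Si](CC)(CC)OS(=O)(=O)C(F)(F)F
Why: The silyl triflate silylates the hindered tertiary alcohol, and the aldehyde has no α-hydrogen, so no enol ether can form.

Step 9
Reactants: 11 tert-butyl(but-3-yn-1-yloxy)dimethylsilane
Product: 14 (E)-6-(tert-butyldimethylsilyloxy)-4-methylhex-3-en-1-ol, via alkenylalane 12 (not isolated), via lithium alanate 13 (not isolated)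
Conditions: AlMe3, Cp2ZrCl2 (20 mol %), CH2Cl2, 0 °C to rt; then n-BuLi, THF, −78 °C; ethylene oxide, −78 to 0 °C
Reagents that add atoms: trimethylaluminium C[Al](C)C; ethylene oxide C1CO1
Why: Negishi carboalumination (Zr-catalysed syn methylalumination) sets the (E)-trisubstituted C12=C13 alkene, and the derived alanate opens ethylene oxide with retention of alkene geometry.

Step 10
Reactants: 14 (E)-6-(tert-butyldimethylsilyloxy)-4-methylhex-3-en-1-ol
Product: 16 ethyl (2Z,5E)-2-bromo-8-(tert-butyldimethylsilyloxy)-6-methylocta-2,5-dienoate, via aldehyde 15 (not isolated)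
Conditions: Dess–Martin periodinane, NaHCO3, CH2Cl2, 0 °C; then Ph3P=C(Br)CO2Et, rt
Reagents that add atoms: ethyl bromo(triphenylphosphoranylidene)acetate CCOC(=O)C(Br)=P(c1ccccc1)(c1ccccc1)c1ccccc1
Why: Dess–Martin oxidation followed at once by Wittig olefination with the neutral stabilised bromo ylide should trap the β,γ-unsaturated aldehyde before it can conjugate; either geometry of the new bromoalkene is usable later.

Step 11
Reactants: 16 ethyl (2Z,5E)-2-bromo-8-(tert-butyldimethylsilyloxy)-6-methylocta-2,5-dienoate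
Product: 17 (2Z,5E)-2-bromo-8-(tert-butyldimethylsilyloxy)-6-methylocta-2,5-dien-1-ol
Conditions: i-Bu2AlH, CH2Cl2, −78 °C
Reagents that add atoms: none
Why: 1,2-Reduction of the enoate by the aluminium hydride at low temperature leaves the alkenyl bromide and the silyl ether intact.

Step 12
Reactants: 17 (2Z,5E)-2-bromo-8-(tert-butyldimethylsilyloxy)-6-methylocta-2,5-dien-1-ol
Product: 18 (2Z,5E)-2-bromo-8-(tert-butyldimethylsilyloxy)-6-methylocta-2,5-dien-1-yl pivalate
Conditions: t-BuCOCl, pyridine, DMAP (cat.), CH2Cl2, 0 °C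
Reagents that add atoms: pivaloyl chloride CC(C)(C)C(=O)Cl
Why: Acylation; the hindered, non-enolisable pivalate should survive ylide formation and is later removed by hydride without touching triethylsilyl ethers.

Step 13
Reactants: 18 (2Z,5E)-2-bromo-8-(tert-butyldimethylsilyloxy)-6-methylocta-2,5-dien-1-yl pivalate
Product: 19 (2Z,5E)-2-bromo-8-hydroxy-6-methylocta-2,5-dien-1-yl pivalate
Conditions: HF·pyridine, pyridine, THF, 0 °C to rt
Reagents that add atoms: none
Why: Fluoride-mediated desilylation is selective for the silyl ether; ester, alkenyl bromide and alkenes are inert.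

Step 14
Reactants: 19 (2Z,5E)-2-bromo-8-hydroxy-6-methylocta-2,5-dien-1-yl pivalate
Product: 20 (2Z,5E)-2-bromo-8-iodo-6-methylocta-2,5-dien-1-yl pivalate
Conditions: I2, PPh3, imidazole, CH2Cl2, 0 °C
Reagents that add atoms: iodine II
Why: Appel-type iodination of the primary homoallylic alcohol by SN2 displacement of the oxyphosphonium group.

Step 15
Reactants: 20 (2Z,5E)-2-bromo-8-iodo-6-methylocta-2,5-dien-1-yl pivalate
Product: 21 [(3E,6Z)-7-bromo-3-methyl-8-(pivaloyloxy)octa-3,6-dien-1-yl]triphenylphosphonium iodide (fragment B)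
Conditions: PPh3, MeCN, 70 °C
Reagents that add atoms: triphenylphosphine c1ccc(cc1)P(c1ccccc1)c1ccccc1
Why: SN2 quaternisation of the phosphine by the primary iodide; the alkenyl bromide and allylic pivalate do not react without a transition metal.

Step 16
Reactants: 21 [(3E,6Z)-7-bromo-3-methyl-8-(pivaloyloxy)octa-3,6-dien-1-yl]triphenylphosphonium iodide; 10 (2S,6S,7R)-2,6-dimethyl-2,7,8-tris(triethylsilyloxy)octanal
Product: 23 (2Z,5E,8Z,10S,14S,15R)-2-bromo-6,10,14-trimethyl-10,15,16-tris(triethylsilyloxy)hexadeca-2,5,8-trien-1-yl pivalate, via ylide 22 (not isolated)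
Conditions: NaN(SiMe3)2, THF, −78 °C; then 10, −78 to 0 °C
Reagents that add atoms: none
Why: Wittig reaction of a non-stabilised ylide under lithium-free conditions should give the (Z)-C9=C10 alkene through the kinetically favoured cis-oxaphosphetane, and the aldehyde has no enolisable centre.

Step 17
Reactants: 23 (2Z,5E,8Z,10S,14S,15R)-2-bromo-6,10,14-trimethyl-10,15,16-tris(triethylsilyloxy)hexadeca-2,5,8-trien-1-yl pivalate
Product: 24 (2Z,5E,8Z,10S,14S,15R)-2-bromo-6,10,14-trimethyl-10,15,16-tris(triethylsilyloxy)hexadeca-2,5,8-trien-1-ol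
Conditions: i-Bu2AlH, CH2Cl2, −78 °C
Reagents that add atoms: none
Why: Reductive cleavage of the pivalate by hydride at low temperature spares the triethylsilyl ethers and the alkenyl bromide.

Step 18
Reactants: 24 (2Z,5E,8Z,10S,14S,15R)-2-bromo-6,10,14-trimethyl-10,15,16-tris(triethylsilyloxy)hexadeca-2,5,8-trien-1-ol
Product: 26 (2Z,5E,8Z,10S,14S,15R)-2-bromo-1-chloro-6,10,14-trimethyl-10,15,16-tris(triethylsilyloxy)hexadeca-2,5,8-triene, via allylic mesylate 25 (not isolated)
Conditions: MeSO2Cl, 2,4,6-collidine, LiCl, DMF, 0 °C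
Reagents that add atoms: lithium chloride [Li+].[Cl-] (methanesulfonyl chloride CS(=O)(=O)Cl supplies the mesyl group of 25 only)
Why: The allylic mesylate formed in situ is displaced by chloride (SN2) to give the primary allylic chloride without allylic transposition.

Step 19
Reactants: 26 (2Z,5E,8Z,10S,14S,15R)-2-bromo-1-chloro-6,10,14-trimethyl-10,15,16-tris(triethylsilyloxy)hexadeca-2,5,8-triene
Product: 27 (2R,3S,7S,8Z,11E,14Z)-15-bromo-16-chloro-3,7,11-trimethyl-2,7-bis(triethylsilyloxy)hexadeca-8,11,14-trienal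
Conditions: (COCl)2, DMSO, CH2Cl2, −78 to −40 °C; then i-Pr2NEt, −78 to 0 °C
Reagents that add atoms: none
Why: Under Swern conditions a primary triethylsilyl ether is cleaved and oxidised directly to the aldehyde while secondary and tertiary silyl ethers remain, and the low temperature and hindered base should keep C3 from epimerising.

Step 20
Reactants: 27 (2R,3S,7S,8Z,11E,14Z)-15-bromo-16-chloro-3,7,11-trimethyl-2,7-bis(triethylsilyloxy)hexadeca-8,11,14-trienal
Product: 29 (1S,2R,3S,7S,8Z,11E,14R)-14-(1-bromoethenyl)-3,7,11-trimethyl-2,7-bis(triethylsilyloxy)cyclotetradeca-8,11-dien-1-ol, via allylchromium 28 (not isolated)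
Conditions: CrCl2 (10 equiv), THF/DMF, rt, slow addition (2 mM)
Reagents that add atoms: none
Why: Nozaki–Hiyama allylation: divalent chromium inserts only into the allylic C–Cl bond (alkenyl bromides need a nickel co-catalyst), and the γ-substituted allylchromium should add at C1 through a chair Zimmerman–Traxler transition state (anti C1/C2) with Felkin–Anh approach anti to the C3 silyloxy group, closing the 14-membered ring under high dilution.

Step 21
Reactants: 29 (1S,2R,3S,7S,8Z,11E,14R)-14-(1-bromoethenyl)-3,7,11-trimethyl-2,7-bis(triethylsilyloxy)cyclotetradeca-8,11-dien-1-ol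
Product: 30 (1S,2R,3S,7S,8Z,11E,14R)-14-(1-bromoethenyl)-3,7,11-trimethyl-2,7-bis(triethylsilyloxy)cyclotetradeca-8,11-dien-1-yl methanesulfonate
Conditions: MeSO2Cl, Et3N, CH2Cl2, −20 °C
Reagents that add atoms: methanesulfonyl chloride CS(=O)(=O)Cl
Why: Sulfene-type mesylation activates the hindered secondary C2 alcohol with retention; all other oxygens are silylated.

Step 22
Reactants: 30 (1S,2R,3S,7S,8Z,11E,14R)-14-(1-bromoethenyl)-3,7,11-trimethyl-2,7-bis(triethylsilyloxy)cyclotetradeca-8,11-dien-1-yl methanesulfonate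
Product: 32 (1S,2R,3R,4S,8S,9Z,12E)-3,8-bis(triethylsilyloxy)cembra-9,12,15(17)-trien-16,2-olide (cis-fused α-methylene-γ-butyrolactone), via carboxylate 31 (not isolated)
Conditions: CO2 (1 atm), NiBr2(dme) (10 mol %), 2,2'-bipyridine (20 mol %), Mn powder, DMA, rt; then 60 °C
Reagents that add atoms: carbon dioxide O=C=O
Why: Proposed new method: zerovalent nickel (from NiBr2(dme), bipyridine and Mn) should insert into the C15–Br bond of 30, the alkenylnickel is reduced by Mn to the monovalent stage and inserts CO2 to give carboxylate 31 (new C15–C16 bond), and on warming the carboxylate oxygen displaces the C2 mesylate from the rear (new O–C2 bond) to give lactone 32. The closest known reaction types are the nickel/Mn reductive carboxylation of alkenyl and aryl (pseudo)halides with CO2 at 1 atm and the displacement of secondary sulfonates by carboxylates with inversion; only their coupling in one flask on a halide that also carries a sulfonate is new. The lactone ring (O, C16, C15, C1, C2) closes 5-exo-tet. The only stereocentre changed is C2, fixed by stereospecific SN2 inversion of the mesylate configuration set in step 20, which turns the anti-adduct relationship into the cis ring fusion with the C2 oxygen syn to the C3 oxygen. The step needs oxidative addition at C(sp2)–Br and not at the secondary C–OMs (secured by the absence of iodide and by the hindered, alkoxy-flanked sulfonate) and O-alkylation instead of elimination or bromide exchange (secured by the intramolecular five-ring closure), and the C3 oxygen is silylated so that it cannot close an epoxide.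

Step 23
Reactants: 32 (1S,2R,3R,4S,8S,9Z,12E)-3,8-bis(triethylsilyloxy)cembra-9,12,15(17)-trien-16,2-olide
Product: 33 (1S,2R,3R,4S,8S,9Z,12R,13R)-12,13-epoxy-3,8-bis(triethylsilyloxy)cembra-9,15(17)-dien-16,2-olide
Conditions: D-fructose-derived Shi ketone (1,2:4,5-di-O-isopropylidene-D-erythro-2,3-hexodiulo-2,6-pyranose), KHSO5 (Oxone), K2CO3, Bu4NHSO4, MeCN/dimethoxymethane–aq. buffer (pH 10.5), 0 °C
Reagents that add atoms: potassium peroxymonosulfate [K+].[O-]S(=O)(=O)OO
Why: Shi epoxidation: the chiral dioxirane should epoxidise the electron-rich (E)-trisubstituted C12=C13 alkene through the spiro transition state to give the (12R,13R)-oxirane under reagent control, while the acrylate and the silyloxy-shielded (Z)-alkene react much more slowly.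

Step 24
Reactants: 33 (1S,2R,3R,4S,8S,9Z,12R,13R)-12,13-epoxy-3,8-bis(triethylsilyloxy)cembra-9,15(17)-dien-16,2-olide
Product: 34 (1S,2R,3R,4S,8S,9Z,12R,13R)-12,13-epoxy-3,8-dihydroxycembra-9,15(17)-dien-16,2-olide (CNP0304380.1)
Conditions: Bu4NF, AcOH, THF, 0 °C to rt
Reagents that add atoms: none
Why: Acetic-acid-buffered fluoride removes both triethylsilyl ethers under near-neutral conditions that should neither open the oxirane nor add to the α-methylene lactone.

Compound list
1 | (S)-citronellal, (3S)-3,7-dimethyloct-6-enal | O=CC[C@@H](C)CCC=C(C)C | starting material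
2 | (2R,3S)-3,7-dimethyl-2-(N-phenylaminooxy)oct-6-enal | O=C[C@H](ONc1ccccc1)[C@@H](C)CCC=C(C)C | intermediate (not isolated)
3 | (2R,3S)-3,7-dimethyl-2-(N-phenylaminooxy)oct-6-en-1-ol | OC[C@H](ONc1ccccc1)[C@@H](C)CCC=C(C)C | intermediate
4 | (2R,3S)-3,7-dimethyloct-6-ene-1,2-diol | OC[C@H](O)[C@@H](C)CCC=C(C)C | intermediate
5 | (2R,3S)-3,7-dimethyl-1,2-bis(triethylsilyloxy)oct-6-ene | CC[Si](CC)(CC)OC[C@H](O[Si](CC)(CC)CC)[C@@H](C)CCC=C(C)C | intermediate
6 | (2E,6S,7R)-2,6-dimethyl-7,8-bis(triethylsilyloxy)oct-2-en-1-ol | CC[Si](CC)(CC)OC[C@H](O[Si](CC)(CC)CC)[C@@H](C)CC/C=C(\C)CO | intermediate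
7 | [(2R,3R)-2-methyl-3-[(3S,4R)-3-methyl-4,5-bis(triethylsilyloxy)pentyl]oxiran-2-yl]methanol | CC[Si](CC)(CC)OC[C@H](O[Si](CC)(CC)CC)[C@@H](C)CC[C@H]1O[C@]1(C)CO | intermediate
8 | (2S,6S,7R)-2,6-dimethyl-7,8-bis(triethylsilyloxy)octane-1,2-diol | CC[Si](CC)(CC)OC[C@H](O[Si](CC)(CC)CC)[C@@H](C)CCC[C@](C)(O)CO | intermediate
9 | (2S,6S,7R)-2-hydroxy-2,6-dimethyl-7,8-bis(triethylsilyloxy)octanal | CC[Si](CC)(CC)OC[C@H](O[Si](CC)(CC)CC)[C@@H](C)CCC[C@](C)(O)C=O | intermediate
10 | (2S,6S,7R)-2,6-dimethyl-2,7,8-tris(triethylsilyloxy)octanal (fragment A, C2–C9) | CC[Si](CC)(CC)OC[C@H](O[Si](CC)(CC)CC)[C@@H](C)CCC[C@](C)(O[Si](CC)(CC)CC)C=O | intermediate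
11 | tert-butyl(but-3-yn-1-yloxy)dimethylsilane | C#CCCO[Si](C)(C)C(C)(C)C | starting material
12 | (E)-[4-(tert-butyldimethylsilyloxy)-2-methylbut-1-en-1-yl]dimethylalane | C[Al](C)/C=C(\C)CCO[Si](C)(C)C(C)(C)C | intermediate (not isolated)
13 | lithium butyl[(E)-4-(tert-butyldimethylsilyloxy)-2-methylbut-1-en-1-yl]dimethylalanate | [Li+].CCCC[Al-](C)(C)/C=C(\C)CCO[Si](C)(C)C(C)(C)C | intermediate (not isolated)
14 | (E)-6-(tert-butyldimethylsilyloxy)-4-methylhex-3-en-1-ol | OCC/C=C(\C)CCO[Si](C)(C)C(C)(C)C | intermediate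
15 | (E)-6-(tert-butyldimethylsilyloxy)-4-methylhex-3-enal | O=CC/C=C(\C)CCO[Si](C)(C)C(C)(C)C | intermediate (not isolated)
16 | ethyl (2Z,5E)-2-bromo-8-(tert-butyldimethylsilyloxy)-6-methylocta-2,5-dienoate | CCOC(=O)/C(Br)=C/C/C=C(\C)CCO[Si](C)(C)C(C)(C)C | intermediate
17 | (2Z,5E)-2-bromo-8-(tert-butyldimethylsilyloxy)-6-methylocta-2,5-dien-1-ol | OC/C(Br)=C/C/C=C(\C)CCO[Si](C)(C)C(C)(C)C | intermediate
18 | (2Z,5E)-2-bromo-8-(tert-butyldimethylsilyloxy)-6-methylocta-2,5-dien-1-yl pivalate | CC(C)(C)C(=O)OC/C(Br)=C/C/C=C(\C)CCO[Si](C)(C)C(C)(C)C | intermediate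
19 | (2Z,5E)-2-bromo-8-hydroxy-6-methylocta-2,5-dien-1-yl pivalate | CC(C)(C)C(=O)OC/C(Br)=C/C/C=C(\C)CCO | intermediate
20 | (2Z,5E)-2-bromo-8-iodo-6-methylocta-2,5-dien-1-yl pivalate | CC(C)(C)C(=O)OC/C(Br)=C/C/C=C(\C)CCI | intermediate
21 | [(3E,6Z)-7-bromo-3-methyl-8-(pivaloyloxy)octa-3,6-dien-1-yl]triphenylphosphonium iodide (fragment B) | CC(C)(C)C(=O)OC/C(Br)=C/C/C=C(\C)CC[P+](c1ccccc1)(c1ccccc1)c1ccccc1.[I-] | intermediate
22 | ylide of 21, (2Z,5E)-2-bromo-6-methyl-8-(triphenylphosphoranylidene)octa-2,5-dien-1-yl pivalate | CC(C)(C)C(=O)OC/C(Br)=C/C/C=C(\C)CC=P(c1ccccc1)(c1ccccc1)c1ccccc1 | intermediate (not isolated)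
23 | (2Z,5E,8Z,10S,14S,15R)-2-bromo-6,10,14-trimethyl-10,15,16-tris(triethylsilyloxy)hexadeca-2,5,8-trien-1-yl pivalate | CC[Si](CC)(CC)OC[C@H](O[Si](CC)(CC)CC)[C@@H](C)CCC[C@](C)(O[Si](CC)(CC)CC)/C=C\C/C(C)=C/C/C=C(\Br)COC(=O)C(C)(C)C | intermediate
24 | (2Z,5E,8Z,10S,14S,15R)-2-bromo-6,10,14-trimethyl-10,15,16-tris(triethylsilyloxy)hexadeca-2,5,8-trien-1-ol | CC[Si](CC)(CC)OC[C@H](O[Si](CC)(CC)CC)[C@@H](C)CCC[C@](C)(O[Si](CC)(CC)CC)/C=C\C/C(C)=C/C/C=C(\Br)CO | intermediate
25 | methanesulfonate of 24 | CC[Si](CC)(CC)OC[C@H](O[Si](CC)(CC)CC)[C@@H](C)CCC[C@](C)(O[Si](CC)(CC)CC)/C=C\C/C(C)=C/C/C=C(\Br)COS(C)(=O)=O | intermediate (not isolated)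
26 | (2Z,5E,8Z,10S,14S,15R)-2-bromo-1-chloro-6,10,14-trimethyl-10,15,16-tris(triethylsilyloxy)hexadeca-2,5,8-triene | CC[Si](CC)(CC)OC[C@H](O[Si](CC)(CC)CC)[C@@H](C)CCC[C@](C)(O[Si](CC)(CC)CC)/C=C\C/C(C)=C/C/C=C(\Br)CCl | intermediate
27 | (2R,3S,7S,8Z,11E,14Z)-15-bromo-16-chloro-3,7,11-trimethyl-2,7-bis(triethylsilyloxy)hexadeca-8,11,14-trienal | O=C[C@H](O[Si](CC)(CC)CC)[C@@H](C)CCC[C@](C)(O[Si](CC)(CC)CC)/C=C\C/C(C)=C/C/C=C(\Br)CCl | intermediate
28 | allylchromium dichloride derived from 27 (CrCl2 in place of Cl at C17) | O=C[C@H](O[Si](CC)(CC)CC)[C@@H](C)CCC[C@](C)(O[Si](CC)(CC)CC)/C=C\C/C(C)=C/C/C=C(\Br)C[Cr](Cl)Cl | intermediate (not isolated)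
29 | (1S,2R,3S,7S,8Z,11E,14R)-14-(1-bromoethenyl)-3,7,11-trimethyl-2,7-bis(triethylsilyloxy)cyclotetradeca-8,11-dien-1-ol | C=C(Br)[C@H]1[C@H](O)[C@H](O[Si](CC)(CC)CC)[C@@H](C)CCC[C@](C)(O[Si](CC)(CC)CC)/C=C\C/C(C)=C/C1 | intermediate
30 | methanesulfonate of 29 | C=C(Br)[C@H]1[C@H](OS(C)(=O)=O)[C@H](O[Si](CC)(CC)CC)[C@@H](C)CCC[C@](C)(O[Si](CC)(CC)CC)/C=C\C/C(C)=C/C1 | intermediate
31 | manganese carboxylate (CO2 in place of Br at C15 of 30) | C=C(C(=O)[O-])[C@H]1[C@H](OS(C)(=O)=O)[C@H](O[Si](CC)(CC)CC)[C@@H](C)CCC[C@](C)(O[Si](CC)(CC)CC)/C=C\C/C(C)=C/C1.[Mn+2].[Br-] | intermediate (not isolated)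
32 | (1S,2R,3R,4S,8S,9Z,12E)-3,8-bis(triethylsilyloxy)cembra-9,12,15(17)-trien-16,2-olide | C=C1C(=O)O[C@H]2[C@H](O[Si](CC)(CC)CC)[C@@H](C)CCC[C@](C)(O[Si](CC)(CC)CC)/C=C\C/C(C)=C/C[C@@H]12 | intermediate
33 | (1S,2R,3R,4S,8S,9Z,12R,13R)-12,13-epoxy-3,8-bis(triethylsilyloxy)cembra-9,15(17)-dien-16,2-olide | C=C1C(=O)O[C@H]2[C@H](O[Si](CC)(CC)CC)[C@@H](C)CCC[C@](C)(O[Si](CC)(CC)CC)/C=C\C[C@@]3(C)O[C@@H]3C[C@@H]12 | intermediate
34 | (1S,2R,3R,4S,8S,9Z,12R,13R)-12,13-epoxy-3,8-dihydroxycembra-9,15(17)-dien-16,2-olide (CNP0304380.1) | C=C1C(=O)O[C@H]2[C@H](O)[C@@H](C)CCC[C@](C)(O)/C=C\C[C@@]3(C)O[C@@H]3C[C@@H]12 | target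

Total step count: 24. Longest linear sequence: 17 steps (steps 1–8, then 16–24); fragment B takes steps 9–15.

Steps most likely to fail

Step 22 (proposed new method). The alkenylnickel intermediate may be protonated instead of carboxylated, the mesylate may be consumed by reduction or by bromide exchange (which would erode the inversion), or elimination may outrun ring closure. The fallback uses known chemistry and sets out from 30. Carbonylation with Pd(PPh3)4 (zerovalent palladium), CO (1 atm), MeOH and Et3N in DMF at 50 °C should convert the alkenyl bromide into the methyl acrylate mesylate F1. LiOH in THF/H2O then saponifies it to the lithium carboxylate F2, which on gentle warming displaces the C2 mesylate with inversion; an acidic work-up re-closes any lactone opened by hydroxide. The route is rejoined at 32.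

Step 20. The allylchromium species may lose bromide to give an allene, chain growth may compete with ring closure if dilution is insufficient, or the facial selectivity at the aldehyde may be poor inside the forming ring. The fallback sets out from 26 and replaces the reducing-metal cyclisation by a pre-formed allyl donor. Bu3SnLi (THF, −78 °C) should displace the allylic chloride to give the allylic stannane F3. Buffered HF·pyridine removes only the primary silyl ether to give the stannyl alcohol F4, and Dess–Martin periodinane oxidises it to the stannyl aldehyde F5. InCl3 (EtOAc, −78 °C to rt, high dilution) then transmetalates the stannane to an allylindium chloride, which should add through a cyclic, anti-selective transition state. The route is rejoined at 29.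

Step 23. The conformation of the 14-membered ring may override the catalyst and erode facial selectivity, the C9=C10 alkene may be epoxidised competitively, or the lactone may be attacked at pH 10.5. The fallback sets out from 32 and forms the oxirane in two stages. NBS in THF/H2O at 0 °C should give the bromohydrin F6 (water opens the bromonium ion at the tertiary C12), and DBU closes it to the oxirane. Because oxygen ends up anti to the bromonium ion, this sequence delivers the diastereomer opposite to direct oxygen transfer on the same face preference, under near-neutral conditions. The route is rejoined at 33.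

Further compounds
F1 | step 22 | methyl acrylate mesylate (CO2Me in place of Br at C15 of 30) | COC(=O)C(=C)[C@H]1[C@H](OS(C)(=O)=O)[C@H](O[Si](CC)(CC)CC)[C@@H](C)CCC[C@](C)(O[Si](CC)(CC)CC)/C=C\C/C(C)=C/C1
F2 | step 22 | lithium carboxylate of F1 | [Li+].[O-]C(=O)C(=C)[C@H]1[C@H](OS(C)(=O)=O)[C@H](O[Si](CC)(CC)CC)[C@@H](C)CCC[C@](C)(O[Si](CC)(CC)CC)/C=C\C/C(C)=C/C1
F3 | step 20 | allylic tributylstannane (SnBu3 in place of Cl in 26) | CC[Si](CC)(CC)OC[C@H](O[Si](CC)(CC)CC)[C@@H](C)CCC[C@](C)(O[Si](CC)(CC)CC)/C=C\C/C(C)=C/C/C=C(\Br)C[Sn](CCCC)(CCCC)CCCC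
F4 | step 20 | stannyl primary alcohol (C2 hydroxyl freed in F3) | OC[C@H](O[Si](CC)(CC)CC)[C@@H](C)CCC[C@](C)(O[Si](CC)(CC)CC)/C=C\C/C(C)=C/C/C=C(\Br)C[Sn](CCCC)(CCCC)CCCC
F5 | step 20 | stannyl aldehyde (C2 aldehyde from F4) | O=C[C@H](O[Si](CC)(CC)CC)[C@@H](C)CCC[C@](C)(O[Si](CC)(CC)CC)/C=C\C/C(C)=C/C/C=C(\Br)C[Sn](CCCC)(CCCC)CCCC
F6 | step 23 | (12R,13S)-13-bromo-12-hydroxy derivative of 32 (bromohydrin) | C=C1C(=O)O[C@H]2[C@H](O[Si](CC)(CC)CC)[C@@H](C)CCC[C@](C)(O[Si](CC)(CC)CC)/C=C\C[C@@](C)(O)[C@@H](Br)C[C@@H]12
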